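The runs come from a simulation with constants of no real substance; noise was put on by code.

We will repeat this flask watching what the catalyst can still pay for rather than the clock. It holds 0.10 M of starting material and 50 µM of free catalyst, with the gas held.

| flask | starting material | gas phase | free catalyst | remark | time |
|---|---|---|---|---|---|
| Saturday's | 0.067 M | 49 mM (held) | 50 µM | run made earlier |  |
| Tuesday's | 0.15 M | 49 mM (held) | 50 µM | run made earlier |  |
| Sunday's | 0.10 M | 49 mM (held) | 100 µM | run made earlier |  |
| flask | 0.10 M | 49 mM (held) | 50 µM |  | 12 h |

| run | time / h | target / % | starting material / % |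
|---|---|---|---|
| Saturday's | 1.00 | 9.4 | 88.7 |
| Saturday's | 2.00 | 22.0 | 77.5 |
| Saturday's | 4.00 | 41.6 | 57.4 |
| Saturday's | 8.00 | 62.6 | 37.4 |
| Saturday's | 15.0 | 77.7 | 21.3 |
| Tuesday's | 1.33 | 15.6 | 86.0 |
| Tuesday's | 4.00 | 39.5 | 60.1 |
| Tuesday's | 6.00 | 48.9 | 50.5 |
| Tuesday's | 10.0 | 60.6 | 39.6 |
| Tuesday's | 15.0 | 65.7 | 35.9 |
| Sunday's | 3.00 | 51.4 | 49.0 |
| Sunday's | 6.00 | 73.1 | 25.6 |
| Sunday's | 8.00 | 80.9 | 19.7 |
| Sunday's | 12.0 | 86.4 | 13.1 |
| Sunday's | 15.0 | 85.7 | 12.0 |

(scatter of a reading: 1 percentage point)

* the target standing at 12 h, as a percentage of the starting material charged
* concentration of dissolved gas in solution at 6.0 h, in percent of saturation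
* the change that raises the amount of target at 12 h, in percent of the starting material charged most ("none" if none brings more than 2 percentage points) (delta / zeta / epsilon / none)
* amount of target at 12 h, in percent of the starting material charged, after delta

- at the start none of the gas is dissolved
- candidate steps: gas phase <-> dissolved gas; starting material + dissolved gas + free catalyst -> free catalyst + target; free catalyst + target -> spent catalyst; 2 dissolved gas -> homo dimer

- delta: doubling the transfer coefficient of the gas phase, all else as stated
- zeta: doubling the saturation concentration of gas phase, all else as stated
- epsilon: doubling the amount of free catalyst, all else as stated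

Saturday's and Tuesday's runs, with different charges, stood level at 4.00 h: 41.6% and 39.5% target. So the early rate is pseudo-first-order in starting material, if dissolved gas stays level, which we assume. By 15.0 h they have parted, with Saturday's at 77.7% and Tuesday's at 65.7%, so something that grows with [target] is stopping the run.

Follow one free catalyst molecule. At each fork it either turns over, at a rate proportional to [starting material], or meets target and is spent, at a rate proportional to [target]. Summing these odds along a run gives a rule: the share of catalyst spent equals the starting charge times (ln(charged/left) minus the fraction reacted), divided by a constant of the run. Tuesday's last reading, taken as the end, gives 0.0620 M for this catalyst budget, the concentration of charge that a given catalyst loading can carry, proportional to that loading. It is a floor, since Tuesday's starting material was still falling, from 39.6% to 35.9%.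

Our flask's budget per charge is 0.620, and since the budget is a floor this gives only a lower estimate of where the run stops, 74.4% target. With 100 µM of catalyst the ratio becomes 1.24 and the lower estimate 88.0%. Sunday's last reading, 85.7%, stands below that. We therefore choose epsilon; the runs do not test zeta.

The forecast said 69%, 97%, zeta and 70.5%, holding that “Rates fade faster at higher target concentration”, and it parts from our choice of epsilon.

The flask gives 68.4%, 85.7%, epsilon and 70.5%; epsilon gains 17 percentage points, zeta 16 points and delta 2.1 points.

    gas phase ⇌ dissolved gas, rate k1*(csat - [dissolved gas]) (kL = 0.0885 min⁻¹)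
    starting material + dissolved gas + free catalyst → free catalyst + target (k = 1140 M⁻² min⁻¹)
    free catalyst + target → spent catalyst (k = 0.0347 M⁻¹ min⁻¹)
    2 dissolved gas → homo dimer (k = 0.153 M⁻¹ min⁻¹)

In this flask the turnover ran fast at the start, with 39% of its work done by 2.40 h, while free catalyst stood at 98.5% at 1.20 h. It slowed as free catalyst fell to 32.0% at 12.0 h, while dissolved gas stayed near 0.0425 M. Our rule, fed 68.4%, spends 75.5% of the catalyst, against 68.0% in the flask, as a floor on the budget should.

With 1.2 × 10⁻⁵ M of catalyst the ratio is 0.149 and the lower estimate of where that run stops 45.2%. That flask stands at 30.1% target at 12.0 h, with 34.2% of its catalyst spent.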